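**Strategy.** The chroman-4-one ring C is disconnected at its aryl ether bond O1–C8a, not at the usual O1–C2 bond. C8a of ring A lies ortho to the C4 ketone, and O1 sits on the only stereocentre, C2. The precursor is therefore an open-chain (S)-β-hydroxy ketone whose aryl ring carries chlorine at the future C8a. Its carbinol centre is set beforehand by copper-catalysed asymmetric conjugate borylation of a chalcone, followed by oxidation. A palladium-catalysed intramolecular C–O coupling then closes ring C in one operation. The C2–O bond is untouched (retention), and the chlorine position fixes the 6-geranyl regiochemistry.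

Key step: step 7

Assumption: C2 of the target is (S) by CIP analysis of the given structure (the natural flavanone series). Abbreviations: geranyl = (2E)-3,7-dimethylocta-2,6-dien-1-yl; MOM = methoxymethyl.

**Step 1**
Reactants: 1 5-chlorobenzene-1,3-diol (5-chlororesorcinol)
Product: 2 1-chloro-3,5-bis(methoxymethoxy)benzene
Conditions: MOMCl (2.5 equiv), iPr2NEt (3 equiv), CH2Cl2, 0 °C to rt
Reagents that add atoms: chloromethyl methyl ether (MOMCl), COCCl
Why: O-alkylation of both phenols (MOM acetal formation) should proceed cleanly and installs the two groups that direct the later metalations.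

**Step 2**
Reactants: 2 1-chloro-3,5-bis(methoxymethoxy)benzene; 3 geranyl bromide
Product: 5 5-chloro-2-geranyl-1,3-bis(methoxymethoxy)benzene, via aryllithium 4 (not isolated)
Conditions: n-BuLi (1.1 equiv), THF, −20 to 0 °C; then CuBr·SMe2 (10 mol %), 3, −40 °C to rt
Reagents that add atoms: none
Why: Directed ortho-metalation should occur at the C–H flanked by both MOM ethers (n-BuLi does not exchange an aryl chloride), and copper-catalysed SN2 allylation at the primary carbon of geranyl bromide should keep the E alkene.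

**Step 3**
Reactants: 6 3-hydroxy-4,5-dimethoxybenzaldehyde
Product: 7 3,4-dimethoxy-5-(methoxymethoxy)benzaldehyde
Conditions: MOMCl (1.3 equiv), iPr2NEt (1.5 equiv), CH2Cl2, 0 °C to rt
Reagents that add atoms: chloromethyl methyl ether (MOMCl), COCCl
Why: MOM ether formation masks the ring B phenol against the organolithium of step 5 and uses the same group as ring A, so one final operation frees all three phenols.

**Step 4**
Reactants: 7 3,4-dimethoxy-5-(methoxymethoxy)benzaldehyde; 8 diethyl {2-[methoxy(methyl)amino]-2-oxoethyl}phosphonate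
Product: 10 (2E)-3-[3,4-dimethoxy-5-(methoxymethoxy)phenyl]-N-methoxy-N-methylprop-2-enamide, via sodium phosphonate carbanion 9 (not isolated)
Conditions: 8, NaH, THF, 0 °C; then 7, 0 °C to rt
Reagents that add atoms: none
Why: Horner–Wadsworth–Emmons olefination of an aryl aldehyde with a stabilised phosphonate should give the E enamide.

**Step 5**
Reactants: 5 5-chloro-2-geranyl-1,3-bis(methoxymethoxy)benzene; 10 (2E)-3-[3,4-dimethoxy-5-(methoxymethoxy)phenyl]-N-methoxy-N-methylprop-2-enamide
Product: 13 (2E)-1-[6-chloro-3-geranyl-2,4-bis(methoxymethoxy)phenyl]-3-[3,4-dimethoxy-5-(methoxymethoxy)phenyl]prop-2-en-1-one, via aryllithium 11 (not isolated), via lithium hemiaminal adduct 12 (not isolated)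
Conditions: 5, n-BuLi, TMEDA, THF, −78 °C, 1 h; then 10, −78 to −40 °C; then H2O
Reagents that add atoms: none
Why: A second directed ortho-metalation at the ring C–H flanked by chlorine and a MOM ether gives an aryllithium that should be stable at −78 °C, and its 1,2-addition to the Weinreb amide (Weinreb ketone synthesis) stops at the chelated adduct 12, which releases the chalcone on quench.

**Step 6**
Reactants: 13 the chalcone of step 5
Product: 15 (3S)-1-[6-chloro-3-geranyl-2,4-bis(methoxymethoxy)phenyl]-3-[3,4-dimethoxy-5-(methoxymethoxy)phenyl]-3-hydroxypropan-1-one, via (S)-boryl ketone 14 (not isolated)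
Conditions: CuCl (5 mol %), NaOtBu (5 mol %), (R)-1-[(S)-2-(diphenylphosphino)ferrocenyl]ethyldicyclohexylphosphine or its mirror image (6 mol %, antipode chosen to give the (S) centre), B2pin2 (1.1 equiv), MeOH (2 equiv), THF, rt; then NaBO3·4H2O, THF/H2O, 0 °C to rt
Reagents that add atoms: bis(pinacolato)diboron, CC1(C)OB(OC1(C)C)B1OC(C)(C)C(C)(C)O1 (boryl group of 14); sodium perborate tetrahydrate, [Na+].[Na+].O[B-]1(O)OO[B-](O)(O)OO1 (hydroxyl oxygen of 15)
Why: Copper-catalysed asymmetric conjugate borylation of the enone sets the benzylic centre under control of the chiral bisphosphine (a monovalent copper boryl adds to one enantiotopic face of the β-carbon), and perborate oxidation of the C–B bond proceeds with retention to give the aldol-type (S)-carbinol; aryl chloride, MOM ethers and the unactivated geranyl alkenes should not react.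

**Step 7**
Reactants: 15 the (S)-β-hydroxy ketone of step 6
Product: 16 (2S)-2-[3,4-dimethoxy-5-(methoxymethoxy)phenyl]-6-geranyl-5,7-bis(methoxymethoxy)-2,3-dihydro-4H-chromen-4-one
Conditions: [Pd(C3H5)Cl]2 (allylpalladium chloride dimer, 2.5 mol %), 2-(di-tert-butylphosphino)-3-methoxy-6-methyl-2',4',6'-triisopropyl-1,1'-biphenyl (RockPhos, 6 mol %), Cs2CO3 (1.5 equiv), toluene, 60 °C
Reagents that add atoms: none
Why: Zerovalent palladium inserts into the C8a–Cl bond, which the ortho C4 ketone activates; Cs2CO3 deprotonates the palladium-bound C2 hydroxyl, and C–O reductive elimination from the seven-membered aryl alkoxide complex of divalent palladium forms the O1–C8a bond. The closest known reaction type is the Buchwald–Hartwig intramolecular etherification of aryl halides with secondary alcohols, which preserves carbinol configuration. Ring C closes as a six-membered ring by ipso substitution at C8a (formally a 6-exo attack of O1 on the chlorine-bearing carbon). No new stereocentre is formed, and C2 keeps its (S) configuration because its C–O and C–H bonds are never broken. The step needs reductive elimination to outrun β-hydride elimination of the palladium alkoxide and base-induced retro-aldol or dehydration of 15; the bulky electron-rich biaryl phosphine, the weak insoluble base and the apolar solvent are chosen to secure this. Chemo- and regioselectivity rest on the substrate, which holds one C–Cl bond and one free hydroxyl, so only the 6-geranyl isomer can form.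

**Step 8**
Reactants: 16 the tris-MOM flavanone of step 7
Product: 17 (2S)-6-geranyl-5,7-dihydroxy-2-(3-hydroxy-4,5-dimethoxyphenyl)-2,3-dihydro-4H-chromen-4-one (target)
Conditions: HCl (3 M aq.)/MeOH 1:4, 50 °C, short reaction time
Reagents that add atoms: none
Why: Acid-catalysed methanolysis of the three MOM acetals (transacetalisation) frees the phenols without base, so C2 should not epimerise through ring opening, and the brief mild acid exposure should spare the geranyl alkenes and the methyl ethers.

**Compound list**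
1 | 5-chlorobenzene-1,3-diol | Oc1cc(O)cc(Cl)c1 | starting material
2 | 1-chloro-3,5-bis(methoxymethoxy)benzene | COCOc1cc(Cl)cc(OCOC)c1 | intermediate
3 | geranyl bromide, (2E)-1-bromo-3,7-dimethylocta-2,6-diene | BrC/C=C(\C)CCC=C(C)C | starting material
4 | [4-chloro-2,6-bis(methoxymethoxy)phenyl]lithium | [Li]c1c(OCOC)cc(Cl)cc1OCOC | intermediate
5 | 5-chloro-2-[(2E)-3,7-dimethylocta-2,6-dien-1-yl]-1,3-bis(methoxymethoxy)benzene | COCOc1cc(Cl)cc(OCOC)c1C/C=C(\C)CCC=C(C)C | intermediate
6 | 3-hydroxy-4,5-dimethoxybenzaldehyde | COc1cc(C=O)cc(O)c1OC | starting material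
7 | 3,4-dimethoxy-5-(methoxymethoxy)benzaldehyde | COCOc1cc(C=O)cc(OC)c1OC | intermediate
8 | diethyl {2-[methoxy(methyl)amino]-2-oxoethyl}phosphonate | CCOP(=O)(OCC)CC(=O)N(C)OC | starting material
9 | sodium salt of the α-carbanion of phosphonate 8 | [Na+].CCOP(=O)(OCC)[CH-]C(=O)N(C)OC | intermediate
10 | (2E)-3-[3,4-dimethoxy-5-(methoxymethoxy)phenyl]-N-methoxy-N-methylprop-2-enamide | COCOc1cc(/C=C/C(=O)N(C)OC)cc(OC)c1OC | intermediate
11 | {6-chloro-3-[(2E)-3,7-dimethylocta-2,6-dien-1-yl]-2,4-bis(methoxymethoxy)phenyl}lithium | COCOc1c([Li])c(Cl)cc(OCOC)c1C/C=C(\C)CCC=C(C)C | intermediate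
12 | lithium alkoxide of the N-methoxy-N-methyl hemiaminal formed from 11 and 10 (racemic at the new carbon) | COCOc1cc(/C=C/C(O[Li])(N(C)OC)c2c(Cl)cc(OCOC)c(C/C=C(\C)CCC=C(C)C)c2OCOC)cc(OC)c1OC | intermediate
13 | (2E)-1-{6-chloro-3-[(2E)-3,7-dimethylocta-2,6-dien-1-yl]-2,4-bis(methoxymethoxy)phenyl}-3-[3,4-dimethoxy-5-(methoxymethoxy)phenyl]prop-2-en-1-one | COCOc1cc(/C=C/C(=O)c2c(Cl)cc(OCOC)c(C/C=C(\C)CCC=C(C)C)c2OCOC)cc(OC)c1OC | intermediate
14 | (3S)-1-{6-chloro-3-[(2E)-3,7-dimethylocta-2,6-dien-1-yl]-2,4-bis(methoxymethoxy)phenyl}-3-[3,4-dimethoxy-5-(methoxymethoxy)phenyl]-3-(4,4,5,5-tetramethyl-1,3,2-dioxaborolan-2-yl)propan-1-one | COCOc1cc([C@@H](B2OC(C)(C)C(C)(C)O2)CC(=O)c2c(Cl)cc(OCOC)c(C/C=C(\C)CCC=C(C)C)c2OCOC)cc(OC)c1OC | intermediate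
15 | (3S)-1-{6-chloro-3-[(2E)-3,7-dimethylocta-2,6-dien-1-yl]-2,4-bis(methoxymethoxy)phenyl}-3-[3,4-dimethoxy-5-(methoxymethoxy)phenyl]-3-hydroxypropan-1-one | COCOc1cc([C@@H](O)CC(=O)c2c(Cl)cc(OCOC)c(C/C=C(\C)CCC=C(C)C)c2OCOC)cc(OC)c1OC | intermediate
16 | (2S)-2-[3,4-dimethoxy-5-(methoxymethoxy)phenyl]-6-[(2E)-3,7-dimethylocta-2,6-dien-1-yl]-5,7-bis(methoxymethoxy)-2,3-dihydro-4H-chromen-4-one | COCOc1cc([C@@H]2CC(=O)c3c(cc(OCOC)c(C/C=C(\C)CCC=C(C)C)c3OCOC)O2)cc(OC)c1OC | intermediate
17 | (2S)-6-[(2E)-3,7-dimethylocta-2,6-dien-1-yl]-5,7-dihydroxy-2-(3-hydroxy-4,5-dimethoxyphenyl)-2,3-dihydro-4H-chromen-4-one | COc1cc([C@@H]2CC(=O)c3c(cc(O)c(C/C=C(\C)CCC=C(C)C)c3O)O2)cc(O)c1OC | target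

**Step count and risks**
Total steps: 8. Longest linear sequence: 6 (steps 1, 2, 5, 6, 7, 8).

Steps most likely to fail:

1. Step 7 (key step). The β-hydroxy ketone may undergo base-induced retro-aldol cleavage or dehydration before the C–O bond forms, the palladium alkoxide may undergo β-hydride elimination, or the product may lose configurational purity by reversible E1cB ring opening. The fallback sets out from 15 and returns at 16, moving the coupling to the alcohol oxidation level, where none of these carbonyl-driven processes can occur. Reduction of 15 with NaBH4 (MeOH, 0 °C) should give (1RS,3S)-1-[6-chloro-3-geranyl-2,4-bis(methoxymethoxy)phenyl]-3-[3,4-dimethoxy-5-(methoxymethoxy)phenyl]propane-1,3-diol F1 as an inconsequential mixture at the new carbinol. The same palladium/RockPhos etherification (Cs2CO3, toluene, 80–90 °C) should then close ring C through the C3 hydroxyl only, since the other hydroxyl could reach C8a only through a four-membered ring. This gives (2S,4RS)-2-[3,4-dimethoxy-5-(methoxymethoxy)phenyl]-6-geranyl-5,7-bis(methoxymethoxy)chroman-4-ol F2. Oxidation of the benzylic alcohol with Dess–Martin periodinane (NaHCO3, CH2Cl2) under non-basic conditions returns 16.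

2. Step 5. The ortho-chloro aryllithium may lose LiCl to give an aryne, the base may instead deprotonate the benzylic–allylic CH2 of the geranyl group, or the aryllithium may add in conjugate fashion to the enamide. The fallback sets out from 1 and returns at 13, avoiding any organolithium next to chlorine. Friedel–Crafts acylation of 1 (AcOH, BF3·OEt2, 90 °C) should give 1-(2-chloro-4,6-dihydroxyphenyl)ethan-1-one F3. Base-mediated C-geranylation with 3 (DBU, THF) between the two phenols should give 1-[6-chloro-3-geranyl-2,4-dihydroxyphenyl]ethan-1-one F4. Protection (NaH, MOMCl, DMF) should give 1-[6-chloro-3-geranyl-2,4-bis(methoxymethoxy)phenyl]ethan-1-one F5. Claisen–Schmidt condensation of F5 with aldehyde 7 (KOH, EtOH, rt) gives chalcone 13.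

3. Step 2. Metalation may occur next to chlorine instead of between the two acetals, leading to aryne formation or the wrong regioisomer, or allylation may take the SN2' course to the linalyl-type isomer. The fallback sets out from 1 and returns at 5 without organometallic chemistry. Acidic-alumina-promoted ortho C-allylation of 1 with geraniol (Al2O3, 1,2-dichloroethane, reflux), which places the chain between the two hydroxyls of 5-substituted resorcinols, should give 5-chloro-2-geranylbenzene-1,3-diol F6. Bis-MOM protection (MOMCl, iPr2NEt, CH2Cl2) then gives 5.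

**Further compounds**
F1 | step 7 | (1RS,3S)-1-{6-chloro-3-[(2E)-3,7-dimethylocta-2,6-dien-1-yl]-2,4-bis(methoxymethoxy)phenyl}-3-[3,4-dimethoxy-5-(methoxymethoxy)phenyl]propane-1,3-diol | COCOc1cc([C@@H](O)CC(O)c2c(Cl)cc(OCOC)c(C/C=C(\C)CCC=C(C)C)c2OCOC)cc(OC)c1OC
F2 | step 7 | (2S,4RS)-2-[3,4-dimethoxy-5-(methoxymethoxy)phenyl]-6-[(2E)-3,7-dimethylocta-2,6-dien-1-yl]-5,7-bis(methoxymethoxy)-3,4-dihydro-2H-chromen-4-ol | COCOc1cc([C@@H]2CC(O)c3c(cc(OCOC)c(C/C=C(\C)CCC=C(C)C)c3OCOC)O2)cc(OC)c1OC
F3 | step 5 | 1-(2-chloro-4,6-dihydroxyphenyl)ethan-1-one | CC(=O)c1c(Cl)cc(O)cc1O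
F4 | step 5 | 1-{6-chloro-3-[(2E)-3,7-dimethylocta-2,6-dien-1-yl]-2,4-dihydroxyphenyl}ethan-1-one | CC(=O)c1c(Cl)cc(O)c(C/C=C(\C)CCC=C(C)C)c1O
F5 | step 5 | 1-{6-chloro-3-[(2E)-3,7-dimethylocta-2,6-dien-1-yl]-2,4-bis(methoxymethoxy)phenyl}ethan-1-one | CC(=O)c1c(Cl)cc(OCOC)c(C/C=C(\C)CCC=C(C)C)c1OCOC
F6 | step 2 | 5-chloro-2-[(2E)-3,7-dimethylocta-2,6-dien-1-yl]benzene-1,3-diol | Oc1cc(Cl)cc(O)c1C/C=C(\C)CCC=C(C)C
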